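## The problem

Target 20 is a 2,3,4-trisubstituted tetrahydrofuran lignan. It is numbered here O1, C2 (3,4,5-trimethoxyphenyl), C3 (C9H2OH), C4 (carbinol C7' with hydroxyl O7' and the 3,4-dimethoxyphenyl ring), C5, and the same labels are kept for these atoms in every intermediate. Its configuration is 2R,3S,4R,7'S: the three ring substituents are all-trans (C2 aryl and C4 arm cis to each other), and a fourth stereocentre, C7', lies outside the ring. Nothing in a monocyclic ether enforces this pattern, and ring thermodynamics cannot reach C7', so C7' and C4 have to be set together by a reaction of known sense and must then control C2. C3 is the only centre that becomes epimerisable once C9 is a carbonyl, and all-trans is the most stable arrangement, so C3 can be corrected late while C2, C4 and C7' cannot. Both benzylic C–O bonds (C2–O1 and C7'–O7') sit on electron-rich rings and ionise under acid, after which the C7' cation eliminates or is captured by the C9 hydroxyl to give a furofuran; a C9 carbonyl also has O1 in the β-position, so strong base invites retro-oxa-Michael opening. The enabling feature is that O7' and C9 can be tied as a γ-lactone with C3 as its α-carbon, and the benzylic ether C2–H bond then lies 1,5 to C3 (C3–C4–C5–O1–C2). A carbenoid at C3 can therefore insert into C2–H and close the tetrahydrofuran onto the lactone as a 3,7-dioxabicyclo[3.3.0]octan-8-one. The cis ring fusion delivers C3 with the wrong configuration, which the end game must invert.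

## Retrosynthesis

**20 back to aldehyde 17 (no skeletal bond cut).** Target 20 is taken back through its O7' silyl ether 19 and the all-trans aldehyde 18 to the all-cis aldehyde 17. C3 can only be inverted while C9 is a carbonyl; the aldehyde is the most easily enolised level and reduces directly to the C9 alcohol. O7' is capped so that it cannot close onto C9 and is freed last with fluoride, because the free diol is acid-sensitive. The forward reaction asked for is a purely thermodynamic epimerisation: in 17 the formyl group is cis to both neighbours, in 18 trans to both.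

**17 back to lactone 14 (reconnect O7'–C9).** Aldehyde 17 comes from Weinreb amide 16, this from hydroxy amide 15, and 15 from opening the bicyclic lactone 14. The amide is preferred to an ester because it stops cleanly at the aldehyde, and to a lactol because that would hide the aldehyde as a cyclic hemiacetal. Precursor 14 is rigid and already carries all four stereocentres. The opening must not touch C2, C4 or C7'.

**14 back to diazo lactone 13 (cut C2–C3, the key step).** Cutting O1–C2 instead would mean closing the ether through a benzylic cation, which gives the thermodynamic exo aryl. Cutting C3–C4 would separate the two centres that are easiest to set together. The C2–C3 cut removes one ring and two stereocentres and leaves a monocyclic trans lactone with only C4 and C7'. The forward reaction must insert at C2–H in preference to hydride shift from C4 and must place the aryl endo.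

**13 back to alcohol 8 and imidate 10 (remove the diazo group, cut O1–benzyl).** Diazo lactone 13 comes from lactone 11 by diazo transfer through the activated 3-trifluoroacetyl lactone 12. Ether 11 is cut between O1 and the benzylic carbon into hydroxymethyl lactone 8 and trichloroacetimidate 10, made from benzyl alcohol 9. The benzyl partner is the electrophile under acid because the alkoxide of 8 would translactonise onto C9.

**8 back to imide 3 and aldehyde 4 (cut C4–C7' and C9–O7').** Alcohol 8 is the reduction product of paraconic acid 7, the acid is freed from lactone imide 6, and 6 is the lactonised form of syn-aldol adduct 5 from succinate imide 3 and aldehyde 4. The syn aldol of a boron imide enolate gives C4 and C7' in one step with a known absolute sense, and the syn adduct closes to the trans lactone needed. Imide 3 is one acylation from oxazolidinone 1 and acid chloride 2, both purchased.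

## Roads not taken

**Alternative 1:** Cut O1–C2 and C3–C4 in a palladium zwitterion (3+2) cycloaddition. Zerovalent palladium from Pd2(dba)3 with a chiral phosphoramidite would ionise vinylethylene carbonate A3 with loss of CO2. The alkoxide would add to the benzylidene carbon of arylidene Meldrum's acid A2, and the stabilised carbanion would close on the internal allyl carbon to give the 2,4-cis spiro adduct A1.
- Merits: two bonds, the ring and the C2/C4 relationship arise in one catalytic asymmetric step from an achiral and a racemic partner. There is no auxiliary and no diazo compound. In step economy to the ring core it is better than the chosen plan.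
- Weak points: A1 contains neither C7' nor the second aryl ring. The vinyl group would have to be degraded by one carbon and the dimethoxyphenyl ring added to the resulting C4 carbonyl carbon, so C7' would rest on 1,2-induction from a ring stereocentre with no clear bias. That carbonyl also has O1 in the β-position. C3 arrives quaternary, so one carboxyl must be removed and C3 set by protonation.
- Comparison: the chosen plan is longer but sets C7' together with C4 at the outset and never has to create the exocyclic carbinol by addition or reduction.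

**Alternative 2:** Cut C2–C3 and C4–C5 in a Prins–pinacol ring contraction. SnCl4 would open dioxolane A5 to the O1=C2 oxocarbenium ion, alkene carbon C3 would attack C2, and C5 would migrate from C7' to C4, giving the all-trans ketone A4.
- Merits: two C–C bonds and all three ring stereocentres are formed directly in the all-trans arrangement through a chair with equatorial substituents. No C3 correction is needed, which is better than the chosen plan.
- Weak points: C7' becomes a ketone and must be reduced under the influence of C4 alone, with uncertain sense. A5 carries a tertiary alkoxy carbon that is both allylic and benzylic to the electron-rich dimethoxyphenyl ring, so ionisation there competes with acetal opening under SnCl4. A5 must itself be made enantiopure, and the sense of chirality transfer depends on whether the aryl group or the tin-bound oxygen sits equatorial.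
- Comparison: the chosen plan sets C7' by an aldol of known sense and keeps cation-prone tertiary centres out of the route, at the price of a diazo intermediate and the C3 inversion.

**Alternative 3:** Cut C4–C5 (and C7'–O) in an oxonium-Prins closure. BF3·OEt2 with acetic acid would ionise the methoxymethyl ether A7 to an O1=C5H2 oxocarbenium ion, styrene carbon C4 would attack C5, and acetate would capture the C7' cation to give diester A6.
- Merits: A6 needs only ester cleavage to reach 20, and C2 and C3 are set beforehand in an open chain. This is the shortest plan on paper.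
- Weak points: C7' is created by external capture of a free dimethoxybenzylic cation, which has little facial bias and can re-ionise. The homoallylic oxocarbenium ion can undergo 2-oxonia-Cope rearrangement to a more stabilised trimethoxybenzylidene oxocarbenium ion, scrambling C2 and C3. The cation can also be trapped by the neighbouring trimethoxyphenyl ring.
- Comparison: Alternative 3 wins on step count. The chosen plan offers control of every centre by a defined element: aldol for C4 and C7', ring fusion and the insertion transition state for C2, thermodynamics for C3.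

Key step: step 8

## Route

Step 1
Reactants: 1 (S)-4-benzyl-1,3-oxazolidin-2-one; 2 methyl 4-chloro-4-oxobutanoate
Product: 3 methyl 4-[(4S)-4-benzyl-2-oxo-1,3-oxazolidin-3-yl]-4-oxobutanoate
Conditions: n-BuLi, THF, −78 °C; then 2, −78 → 0 °C
Reagents that add atoms: none
Why: N-acylation of a lithiated oxazolidinone; the acid chloride reacts far faster than the methyl ester at low temperature, so only the imide forms.

Step 2
Reactants: 3 methyl 4-[(4S)-4-benzyl-2-oxo-1,3-oxazolidin-3-yl]-4-oxobutanoate; 4 3,4-dimethoxybenzaldehyde
Product: 6 (4S)-4-benzyl-3-{[(2S,3S)-2-(3,4-dimethoxyphenyl)-5-oxotetrahydrofuran-3-yl]carbonyl}-1,3-oxazolidin-2-one (trans lactone), via syn-aldol hydroxy ester 5 (not isolated)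
Conditions: Bu2BOTf, i-Pr2NEt, CH2Cl2, 0 °C; 4, −78 → 0 °C; pH 7 phosphate buffer, MeOH, H2O2, 0 °C → rt
Reagents that add atoms: none
Why: Evans syn aldol: soft enolisation gives the Z boron enolate of the imide only, and the chair transition state with the benzyl group shielding one face should set C4 and C7' as the (S,S) syn adduct 5. The γ-hydroxy ester of 5 is expected to close with loss of methanol to the trans lactone on warming or during work-up.

Step 3
Reactants: 6 (4S)-4-benzyl-3-{[(2S,3S)-2-(3,4-dimethoxyphenyl)-5-oxotetrahydrofuran-3-yl]carbonyl}-1,3-oxazolidin-2-one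
Product: 7 (2S,3S)-2-(3,4-dimethoxyphenyl)-5-oxotetrahydrofuran-3-carboxylic acid
Conditions: LiOH, H2O2, THF–H2O, 0 °C; Na2SO3; HCl to pH 2
Reagents that add atoms: hydrogen peroxide (as LiOOH), OO
Why: Hydroperoxide cleavage of the exocyclic imide carbonyl without epimerisation; any lactone opened by hydroxide recloses on acidification, and the auxiliary is recovered.

Step 4
Reactants: 7 (2S,3S)-2-(3,4-dimethoxyphenyl)-5-oxotetrahydrofuran-3-carboxylic acid
Product: 8 (4R,5S)-5-(3,4-dimethoxyphenyl)-4-(hydroxymethyl)dihydrofuran-2(3H)-one
Conditions: BH3·SMe2, THF, 0 °C → rt; MeOH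
Reagents that add atoms: none
Why: Chemoselective borane reduction of a carboxylic acid (through the acyloxyborane) in the presence of a lactone; the non-basic conditions avoid translactonisation.

Step 5
Reactants: 9 3,4,5-trimethoxybenzyl alcohol
Product: 10 3,4,5-trimethoxybenzyl 2,2,2-trichloroacetimidate
Conditions: Cl3CCN, DBU (cat.), CH2Cl2, 0 °C
Reagents that add atoms: trichloroacetonitrile, N#CC(Cl)(Cl)Cl
Why: Base-catalysed addition of an alcohol to trichloroacetonitrile, the standard preparation of benzylic trichloroacetimidates.

Step 6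
Reactants: 8 (4R,5S)-5-(3,4-dimethoxyphenyl)-4-(hydroxymethyl)dihydrofuran-2(3H)-one; 10 3,4,5-trimethoxybenzyl 2,2,2-trichloroacetimidate
Product: 11 (4R,5S)-5-(3,4-dimethoxyphenyl)-4-{[(3,4,5-trimethoxybenzyl)oxy]methyl}dihydrofuran-2(3H)-one
Conditions: TfOH (cat.), CH2Cl2, 0 °C
Reagents that add atoms: none
Why: Acid-catalysed O-benzylation with a trichloroacetimidate forms the O1–C2 bond; no alkoxide of 8 is generated, so translactonisation onto C9 is avoided.

Step 7
Reactants: 11 (4R,5S)-5-(3,4-dimethoxyphenyl)-4-{[(3,4,5-trimethoxybenzyl)oxy]methyl}dihydrofuran-2(3H)-one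
Product: 13 (4R,5S)-3-diazo-5-(3,4-dimethoxyphenyl)-4-{[(3,4,5-trimethoxybenzyl)oxy]methyl}dihydrofuran-2(3H)-one, via 3-trifluoroacetyl lactone 12 (not isolated)
Conditions: LiN(SiMe3)2, THF, −78 °C; CF3CO2CH2CF3; aq. HCl work-up; then 4-acetamidobenzenesulfonyl azide, Et3N, H2O, MeCN, rt
Reagents that add atoms: 4-acetamidobenzenesulfonyl azide, CC(=O)Nc1ccc(cc1)S(=O)(=O)N=[N+]=[N-]; 2,2,2-trifluoroethyl trifluoroacetate, O=C(OCC(F)(F)F)C(F)(F)F (its acyl group is present in 12 only)
Why: Detrifluoroacetylative diazo transfer: Claisen-type trifluoroacetylation of the lactone enolate activates C3, the sulfonyl azide transfers N2, and the trifluoroacetyl group leaves on the sulfonamide. C4 and C7' carry no acidic hydrogen and are untouched.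

Step 8
Reactants: 13 (4R,5S)-3-diazo-5-(3,4-dimethoxyphenyl)-4-{[(3,4,5-trimethoxybenzyl)oxy]methyl}dihydrofuran-2(3H)-one
Product: 14 (3S,3aR,6R,6aS)-3-(3,4-dimethoxyphenyl)-6-(3,4,5-trimethoxyphenyl)tetrahydro-1H,3H-furo[3,4-c]furan-1-one, that is (1S,2R,5R,6S)-6-exo-(3,4-dimethoxyphenyl)-2-endo-(3,4,5-trimethoxyphenyl)-3,7-dioxabicyclo[3.3.0]octan-8-one
Conditions: Rh2(OAc)4 (2 mol %), CH2Cl2, rt, slow addition of 13
Reagents that add atoms: none
Why: Rh2(OAc)4 should decompose 13 with loss of N2 to an electrophilic divalent rhodium carbenoid at C3, which inserts into the benzylic ether C2–H bond through a concerted, asynchronous three-centre transition state with hydride-like transfer. The closest known reaction type is the rhodium carbenoid 1,5 C–H insertion of α-diazo-γ-butyrolactones into ether α-C–H bonds. The tetrahydrofuran closes in the five-membered (1,5) mode, the only one that reaches a C–H bond activated by both the ether oxygen and the trimethoxyphenyl ring. C3 is set by the ring fusion, since a bicyclo[3.3.0] lactone can only be cis, so C3 bonds to C2 on the face of the lactone that carries the C4–C5 bond. C2 is set by the resident C4 centre through a chair-like transition state in which the aryl group sits pseudo-equatorial, away from the carboxylate ligands; this is expected to place it endo, cis to the C4–C7' arm, as the target requires. The step needs chemoselectivity for insertion over 1,2-hydride shift from C4, carbenoid dimerisation and attack on the arenes. The hydridic, doubly activated C2–H bond, the carboxylate-ligated catalyst and a low standing concentration of 13 should secure it.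

Step 9
Reactants: 14 (3S,3aR,6R,6aS)-3-(3,4-dimethoxyphenyl)-6-(3,4,5-trimethoxyphenyl)tetrahydro-1H,3H-furo[3,4-c]furan-1-one
Product: 15 (2R,3S,4R)-4-[(S)-(3,4-dimethoxyphenyl)(hydroxy)methyl]-N-methoxy-N-methyl-2-(3,4,5-trimethoxyphenyl)tetrahydrofuran-3-carboxamide (ring substituents all-cis)
Conditions: Me3Al, MeNHOMe·HCl, CH2Cl2, 0 °C → rt; aq. potassium sodium tartrate
Reagents that add atoms: N,O-dimethylhydroxylamine hydrochloride, CNOC.Cl
Why: Weinreb aminolysis of a lactone by the aluminium amide cleaves C9–O7' without touching a stereocentre; 15 is taken on crude at once because a γ-hydroxy amide can relactonise.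

Step 10
Reactants: 15 (2R,3S,4R)-4-[(S)-(3,4-dimethoxyphenyl)(hydroxy)methyl]-N-methoxy-N-methyl-2-(3,4,5-trimethoxyphenyl)tetrahydrofuran-3-carboxamide
Product: 16 (2R,3S,4R)-4-[(S)-(tert-butyldimethylsilyloxy)(3,4-dimethoxyphenyl)methyl]-N-methoxy-N-methyl-2-(3,4,5-trimethoxyphenyl)tetrahydrofuran-3-carboxamide
Conditions: TBSOTf, 2,6-lutidine, CH2Cl2, −78 → 0 °C
Reagents that add atoms: tert-butyldimethylsilyl trifluoromethanesulfonate, CC(C)(C)[Si](C)(C)OS(=O)(=O)C(F)(F)F
Why: Silylation of a hindered secondary alcohol with a silyl triflate and a non-nucleophilic base; it blocks relactonisation and protects O7' through the reduction and base steps.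

Step 11
Reactants: 16 (2R,3S,4R)-4-[(S)-(tert-butyldimethylsilyloxy)(3,4-dimethoxyphenyl)methyl]-N-methoxy-N-methyl-2-(3,4,5-trimethoxyphenyl)tetrahydrofuran-3-carboxamide
Product: 17 (2R,3S,4R)-4-[(S)-(tert-butyldimethylsilyloxy)(3,4-dimethoxyphenyl)methyl]-2-(3,4,5-trimethoxyphenyl)tetrahydrofuran-3-carbaldehyde (all-cis)
Conditions: i-Bu2AlH, THF, −78 °C; aq. potassium sodium tartrate
Reagents that add atoms: none
Why: Reduction of a Weinreb amide stops at the aldehyde because the chelated aluminium hemiaminal survives until work-up.

Step 12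
Reactants: 17 (2R,3S,4R)-4-[(S)-(tert-butyldimethylsilyloxy)(3,4-dimethoxyphenyl)methyl]-2-(3,4,5-trimethoxyphenyl)tetrahydrofuran-3-carbaldehyde
Product: 19 [(2R,3S,4R)-4-[(S)-(tert-butyldimethylsilyloxy)(3,4-dimethoxyphenyl)methyl]-2-(3,4,5-trimethoxyphenyl)tetrahydrofuran-3-yl]methanol (all-trans), via all-trans aldehyde 18 (not isolated)
Conditions: DBU, CH2Cl2, rt; then MeOH, NaBH4, 0 °C
Reagents that add atoms: none
Why: Base-mediated epimerisation of an aldehyde α-centre through its enolate: the formyl group of 17 is cis to both neighbours, so equilibrium should lie far on the side of all-trans 18. NaBH4 then reduces the aldehyde and fixes C3, while C2, C4 and C7' carry no acidic hydrogen.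

Step 13
Reactants: 19 [(2R,3S,4R)-4-[(S)-(tert-butyldimethylsilyloxy)(3,4-dimethoxyphenyl)methyl]-2-(3,4,5-trimethoxyphenyl)tetrahydrofuran-3-yl]methanol
Product: 20 [(2R,3S,4R)-4-[(S)-(3,4-dimethoxyphenyl)(hydroxy)methyl]-2-(3,4,5-trimethoxyphenyl)tetrahydrofuran-3-yl]methanol
Conditions: Bu4NF, THF, 0 °C → rt
Reagents that add atoms: none
Why: Fluoride cleavage of a silyl ether under non-acidic conditions, so neither benzylic C–O bond is ionised; a silyl shift between O7' and O9 would not matter because the group is removed here.

## Compound list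

1 | (S)-4-benzyl-1,3-oxazolidin-2-one | O=C1N[C@@H](Cc2ccccc2)CO1 | starting material
2 | methyl 4-chloro-4-oxobutanoate | COC(=O)CCC(Cl)=O | starting material
3 | methyl 4-[(4S)-4-benzyl-2-oxo-1,3-oxazolidin-3-yl]-4-oxobutanoate | COC(=O)CCC(=O)N1[C@@H](Cc2ccccc2)COC1=O | intermediate
4 | 3,4-dimethoxybenzaldehyde | COc1ccc(C=O)cc1OC | starting material
5 | methyl (3S)-3-[(S)-(3,4-dimethoxyphenyl)(hydroxy)methyl]-4-[(4S)-4-benzyl-2-oxo-1,3-oxazolidin-3-yl]-4-oxobutanoate (syn-aldol hydroxy ester) | COC(=O)C[C@@H]([C@H](O)c1ccc(OC)c(OC)c1)C(=O)N1[C@@H](Cc2ccccc2)COC1=O | intermediate (not isolated)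
6 | (4S)-4-benzyl-3-{[(2S,3S)-2-(3,4-dimethoxyphenyl)-5-oxotetrahydrofuran-3-yl]carbonyl}-1,3-oxazolidin-2-one | COc1ccc([C@H]2OC(=O)C[C@@H]2C(=O)N3[C@@H](Cc4ccccc4)COC3=O)cc1OC | intermediate
7 | (2S,3S)-2-(3,4-dimethoxyphenyl)-5-oxotetrahydrofuran-3-carboxylic acid | COc1ccc([C@H]2OC(=O)C[C@@H]2C(=O)O)cc1OC | intermediate
8 | (4R,5S)-5-(3,4-dimethoxyphenyl)-4-(hydroxymethyl)dihydrofuran-2(3H)-one | COc1ccc([C@H]2OC(=O)C[C@@H]2CO)cc1OC | intermediate
9 | 3,4,5-trimethoxybenzyl alcohol | COc1cc(CO)cc(OC)c1OC | starting material
10 | 3,4,5-trimethoxybenzyl 2,2,2-trichloroacetimidate | COc1cc(COC(=N)C(Cl)(Cl)Cl)cc(OC)c1OC | intermediate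
11 | (4R,5S)-5-(3,4-dimethoxyphenyl)-4-{[(3,4,5-trimethoxybenzyl)oxy]methyl}dihydrofuran-2(3H)-one | COc1ccc([C@H]2OC(=O)C[C@@H]2COCc3cc(OC)c(OC)c(OC)c3)cc1OC | intermediate
12 | (4R,5S)-5-(3,4-dimethoxyphenyl)-3-(trifluoroacetyl)-4-{[(3,4,5-trimethoxybenzyl)oxy]methyl}dihydrofuran-2(3H)-one (C3 epimers and enol form) | COc1ccc([C@H]2OC(=O)C(C(=O)C(F)(F)F)[C@@H]2COCc3cc(OC)c(OC)c(OC)c3)cc1OC | intermediate (not isolated)
13 | (4R,5S)-3-diazo-5-(3,4-dimethoxyphenyl)-4-{[(3,4,5-trimethoxybenzyl)oxy]methyl}dihydrofuran-2(3H)-one | COc1ccc([C@H]2OC(=O)C(=[N+]=[N-])[C@@H]2COCc3cc(OC)c(OC)c(OC)c3)cc1OC | intermediate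
14 | (3S,3aR,6R,6aS)-3-(3,4-dimethoxyphenyl)-6-(3,4,5-trimethoxyphenyl)tetrahydro-1H,3H-furo[3,4-c]furan-1-one (cis-fused, 6-aryl endo, 3-aryl exo) | COc1ccc([C@@H](O5)[C@H]2CO[C@@H](c3cc(OC)c(OC)c(OC)c3)[C@H]2C5=O)cc1OC | intermediate
15 | (2R,3S,4R)-4-[(S)-(3,4-dimethoxyphenyl)(hydroxy)methyl]-N-methoxy-N-methyl-2-(3,4,5-trimethoxyphenyl)tetrahydrofuran-3-carboxamide (all-cis) | COc1ccc([C@@H](O)[C@H]2CO[C@@H](c3cc(OC)c(OC)c(OC)c3)[C@H]2C(=O)N(C)OC)cc1OC | intermediate
16 | (2R,3S,4R)-4-[(S)-(tert-butyldimethylsilyloxy)(3,4-dimethoxyphenyl)methyl]-N-methoxy-N-methyl-2-(3,4,5-trimethoxyphenyl)tetrahydrofuran-3-carboxamide (all-cis) | COc1ccc([C@@H](O[Si](C)(C)C(C)(C)C)[C@H]2CO[C@@H](c3cc(OC)c(OC)c(OC)c3)[C@H]2C(=O)N(C)OC)cc1OC | intermediate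
17 | (2R,3S,4R)-4-[(S)-(tert-butyldimethylsilyloxy)(3,4-dimethoxyphenyl)methyl]-2-(3,4,5-trimethoxyphenyl)tetrahydrofuran-3-carbaldehyde (all-cis) | COc1ccc([C@@H](O[Si](C)(C)C(C)(C)C)[C@H]2CO[C@@H](c3cc(OC)c(OC)c(OC)c3)[C@H]2C=O)cc1OC | intermediate
18 | (2R,3R,4R)-4-[(S)-(tert-butyldimethylsilyloxy)(3,4-dimethoxyphenyl)methyl]-2-(3,4,5-trimethoxyphenyl)tetrahydrofuran-3-carbaldehyde (all-trans) | COc1ccc([C@@H](O[Si](C)(C)C(C)(C)C)[C@H]2CO[C@@H](c3cc(OC)c(OC)c(OC)c3)[C@@H]2C=O)cc1OC | intermediate (not isolated)
19 | [(2R,3S,4R)-4-[(S)-(tert-butyldimethylsilyloxy)(3,4-dimethoxyphenyl)methyl]-2-(3,4,5-trimethoxyphenyl)tetrahydrofuran-3-yl]methanol (all-trans) | COc1ccc([C@@H](O[Si](C)(C)C(C)(C)C)[C@H]2CO[C@@H](c3cc(OC)c(OC)c(OC)c3)[C@@H]2CO)cc1OC | intermediate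
20 | [(2R,3S,4R)-4-[(S)-(3,4-dimethoxyphenyl)(hydroxy)methyl]-2-(3,4,5-trimethoxyphenyl)tetrahydrofuran-3-yl]methanol | COc1ccc([C@@H](O)[C@H]2CO[C@@H](c3cc(OC)c(OC)c(OC)c3)[C@@H]2CO)cc1OC | target

## Step count and risks

Total step count: 13. Longest linear sequence: 12 (steps 1–4 and 6–13); step 5 is a one-step branch.

**Step 8 (key step).**
- What may go wrong: 1,2-hydride migration from C4 to the carbenoid carbon, which consumes the diazo compound without forming the ring; erosion of the endo preference at C2; carbenoid attack on one of the electron-rich arenes.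
- Fallback: it sets out from alcohol 8 and returns at 14. Acid-catalysed acetal exchange of 8 with commercial 3,4,5-trimethoxybenzaldehyde dimethyl acetal (pyridinium p-toluenesulfonate, removal of methanol) would give the mixed methyl acetal F1. LiN(SiMe3)2 and Me3SiCl would convert its lactone into the trimethylsilyl ketene acetal F2. Catalytic Me3SiOTf at −78 °C would ionise the acetal to the O1=C2 oxocarbenium ion, which the ketene acetal carbon C3 would capture in an intramolecular Mukaiyama-type addition, giving 14 with the cis fusion again enforced.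
- Trade-off: the same bond and ring form by a polar path with no diazo compound and no hydride shift. The C2 configuration of an ionic closure is less predictable and would have to be established; an unwanted epimer would be removed at 14.

**Step 12.**
- What may go wrong: β-elimination of O1 from the C3 enolate (retro-oxa-Michael opening of the ring) on prolonged exposure to base, or reduction before equilibration is complete. The ring opening is the reverse of a 5-endo closure and should be slow, but it is the main threat.
- Fallback: it sets out from 14 and returns at 20. NaOMe in MeOH at reflux would open the lactone reversibly to the cis hydroxy ester, whose C3 can epimerise. The all-trans methyl ester F3 cannot relactonise, because a trans-fused bicyclo[3.3.0] lactone is too strained, and should accumulate. LiAlH4 in THF at 0 °C would reduce F3 to 20.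
- Trade-off: the epimerisation moves to the ester level and needs no protecting group, which would shorten the route by three steps. It is held in reserve because the position of the lactone/hydroxy ester equilibrium is not known.

**Step 9 (with step 10).**
- What may go wrong: slow aminolysis at a carbonyl flanked by the endo aryl group, and relactonisation of 15 with loss of the amine before O7' is silylated.
- Fallback: it sets out from 14 and returns at 20. i-Bu2AlH in CH2Cl2 at −78 °C would give the lactol F4. K2CO3 in MeOH would equilibrate F4 through its open hydroxy aldehyde form to the all-trans hydroxy aldehyde F5, which cannot close to a trans-fused lactol. NaBH4, added only after equilibration, would give 20.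

**Step 6.**
- What may go wrong: Friedel–Crafts benzylation of the dimethoxyphenyl ring or self-condensation of the imidate, and acid-induced ionisation of the C7'–O bond of the lactone with loss of the trans relationship.
- Fallback: it sets out from 8 and returns at 11. 3,4,5-Trimethoxybenzyl bromide F6, made from 9 with PBr3, would alkylate 8 in the presence of Ag2O in CH2Cl2 in the dark. This silver-assisted Williamson etherification runs under essentially neutral conditions and generates neither a free benzylic cation nor a free alkoxide.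

## Further compounds

F1 | step 8 | (4R,5S)-5-(3,4-dimethoxyphenyl)-4-{[methoxy(3,4,5-trimethoxyphenyl)methoxy]methyl}dihydrofuran-2(3H)-one (acetal epimers) | COc1ccc([C@H]2OC(=O)C[C@@H]2COC(OC)c3cc(OC)c(OC)c(OC)c3)cc1OC
F2 | step 8 | trimethylsilyl ketene acetal of F1, (4R,5S)-5-(3,4-dimethoxyphenyl)-4-{[methoxy(3,4,5-trimethoxyphenyl)methoxy]methyl}-2-(trimethylsilyloxy)-4,5-dihydrofuran | COc1ccc([C@H]2OC(O[Si](C)(C)C)=C[C@@H]2COC(OC)c3cc(OC)c(OC)c(OC)c3)cc1OC
F3 | step 12 | methyl (2R,3R,4R)-4-[(S)-(3,4-dimethoxyphenyl)(hydroxy)methyl]-2-(3,4,5-trimethoxyphenyl)tetrahydrofuran-3-carboxylate (all-trans) | COc1ccc([C@@H](O)[C@H]2CO[C@@H](c3cc(OC)c(OC)c(OC)c3)[C@@H]2C(=O)OC)cc1OC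
F4 | step 9 | (3S,3aR,6R,6aS)-3-(3,4-dimethoxyphenyl)-6-(3,4,5-trimethoxyphenyl)tetrahydro-1H,3H-furo[3,4-c]furan-1-ol (lactol, anomers) | COc1ccc([C@@H](O5)[C@H]2CO[C@@H](c3cc(OC)c(OC)c(OC)c3)[C@H]2C5O)cc1OC
F5 | step 9 | (2R,3R,4R)-4-[(S)-(3,4-dimethoxyphenyl)(hydroxy)methyl]-2-(3,4,5-trimethoxyphenyl)tetrahydrofuran-3-carbaldehyde (all-trans) | COc1ccc([C@@H](O)[C@H]2CO[C@@H](c3cc(OC)c(OC)c(OC)c3)[C@@H]2C=O)cc1OC
F6 | step 6 | 3,4,5-trimethoxybenzyl bromide | COc1cc(CBr)cc(OC)c1OC
A1 | alternative 1 | 2,4-cis spiro adduct, 2-(3,4,5-trimethoxyphenyl)-4-vinyltetrahydrofuran-3,3-dicarboxylic acid isopropylidene ester | C=C[C@H]1CO[C@@H](c2cc(OC)c(OC)c(OC)c2)C13C(=O)OC(C)(C)OC3=O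
A2 | alternative 1 | 2,2-dimethyl-5-(3,4,5-trimethoxybenzylidene)-1,3-dioxane-4,6-dione | COc1cc(C=C2C(=O)OC(C)(C)OC2=O)cc(OC)c1OC
A3 | alternative 1 | 4-vinyl-1,3-dioxolan-2-one (racemic) | C=CC1COC(=O)O1
A4 | alternative 2 | all-trans 4-(3,4-dimethoxybenzoyl)-3-[(tert-butyldiphenylsilyloxy)methyl]-2-(3,4,5-trimethoxyphenyl)tetrahydrofuran | COc1ccc(C(=O)[C@H]2CO[C@@H](c3cc(OC)c(OC)c(OC)c3)[C@@H]2CO[Si](c4ccccc4)(c4ccccc4)C(C)(C)C)cc1OC
A5 | alternative 2 | (4S)-4-[(E)-3-(tert-butyldiphenylsilyloxy)prop-1-enyl]-4-(3,4-dimethoxyphenyl)-2-(3,4,5-trimethoxyphenyl)-1,3-dioxolane (either acetal epimer; carbinol configuration as required by an aryl-equatorial chair) | COc1ccc([C@@]2(/C=C/CO[Si](c3ccccc3)(c3ccccc3)C(C)(C)C)COC(c3cc(OC)c(OC)c(OC)c3)O2)cc1OC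
A6 | alternative 3 | C7' acetate and C9 pivalate of the target | COc1ccc([C@@H](OC(C)=O)[C@H]2CO[C@@H](c3cc(OC)c(OC)c(OC)c3)[C@@H]2COC(=O)C(C)(C)C)cc1OC
A7 | alternative 3 | (2S,3E)-4-(3,4-dimethoxyphenyl)-2-[(R)-(methoxymethoxy)(3,4,5-trimethoxyphenyl)methyl]but-3-en-1-yl 2,2-dimethylpropanoate | COc1ccc(/C=C/[C@@H](COC(=O)C(C)(C)C)[C@@H](OCOC)c2cc(OC)c(OC)c(OC)c2)cc1OC
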